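**Retrosynthetic overview**
1. Target 13 ⇐ hydroxy butenolide 12 by intramolecular oxa-Michael addition (9α-OH → C13); the spiro tetrahydrofuran is the last ring formed.
2. The 7-oxo/8β-OAc/9α-OH triad of 12 ⇐ trans 7β-acetoxy-8α,9α-epoxide 9 (acetoxonium opening, inversion at C8) ⇐ 8-en-7-one 6 ⇐ 8(9)-ene 5 ⇐ dehydration of carbinol 4.
3. Butenolide of 4 ⇐ 3-furyl ring of (+)-marrubiin 1 by singlet-oxygen [4+2] cycloaddition (key step), Kornblum–DeLaMare opening and borohydride reduction.
4. Rings A and B and the 19,6β-lactone (C4, C5, C6, C10) are bought in 1. Forward ring order: butenolide (from the endoperoxide) → transient epoxide/acetoxonium → spiro tetrahydrofuran.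

Assumption: (+)-marrubiin, the bulk furanolabdane lactone of white horehound sold as a catalogue phytochemical, is taken as the commercial chiral starting material. Labdane numbering is used, α/β mean below/above the decalin plane, and in "X,Y-olide" the carbonyl carbon is named first.

**Step 1**
Reactants: 1 (+)-marrubiin
Product: 4 9α-hydroxylabd-13-ene-19,6β:15,16-diolide, via furan endoperoxide 2 (not isolated), via 16-hydroxybutenolide 3 (not isolated)
Conditions: O2, hν (visible), tetraphenylporphyrin (cat.), i-Pr2NEt, CH2Cl2, −78 °C; then NaBH4, MeOH, −78 → 0 °C; then 1 M HCl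
Reagents that add atoms: dioxygen (used as singlet oxygen), O=O
Why: The 3-alkylfuran is the only singlet-oxygen-reactive site and undergoes [4+2] cycloaddition to the 2,5-endoperoxide; Hünig's base removes the less hindered bridgehead H (C15) in a Kornblum–DeLaMare fragmentation so C15 becomes the carbonyl, and NaBH4 reduces the masked C16 aldehyde with relactonisation to the β-substituted butenolide, with no stereocentre touched.

**Step 2**
Reactants: 4 9α-hydroxylabd-13-ene-19,6β:15,16-diolide
Product: 5 labda-8,13-diene-19,6β:15,16-diolide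
Conditions: SOCl2, pyridine, CH2Cl2, −10 °C; crude product then I2 (5 mol%), PhH, 60 °C
Reagents that add atoms: none
Why: Anti E2 elimination of the chlorosulfite through the trans-diaxial 8β-H gives the tetrasubstituted 8(9)-ene, and I2 isomerises any 9(11)-ene to the same thermodynamic alkene; C8 and C9 are erased here on purpose and rebuilt in steps 6 and 7.

**Step 3**
Reactants: 5 labda-8,13-diene-19,6β:15,16-diolide
Product: 6 7-oxolabda-8,13-diene-19,6β:15,16-diolide
Conditions: CrO3, 3,5-dimethylpyrazole, CH2Cl2, −20 °C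
Reagents that add atoms: chromium trioxide, O=[Cr](=O)=O
Why: Salmond-type allylic oxidation attacks the ring methylene whose axial 7α-H is aligned with the alkene π system, whereas the C11 hydrogens are twisted out of alignment by allylic strain and the butenolide is electron-poor, giving the 8-en-7-one.

**Step 4**
Reactants: 6 7-oxolabda-8,13-diene-19,6β:15,16-diolide
Product: 7 7β-hydroxylabda-8,13-diene-19,6β:15,16-diolide
Conditions: NaBH4, CeCl3·7H2O, MeOH, −40 °C
Reagents that add atoms: none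
Why: Luche 1,2-reduction delivers hydride to the enone carbonyl from the α face, away from the 6β-lactone oxygen, giving the pseudo-equatorial 7β-alcohol without touching the butenolide or the lactones.

**Step 5**
Reactants: 7 7β-hydroxylabda-8,13-diene-19,6β:15,16-diolide
Product: 8 7β-acetoxylabda-8,13-diene-19,6β:15,16-diolide
Conditions: Ac2O, DMAP (cat.), pyridine, rt
Reagents that add atoms: acetic anhydride, CC(=O)OC(C)=O
Why: DMAP-catalysed acetylation of the only free hydroxyl installs the acetyl group that is later relayed to O8.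

**Step 6**
Reactants: 8 7β-acetoxylabda-8,13-diene-19,6β:15,16-diolide
Product: 9 7β-acetoxy-8α,9α-epoxylabd-13-ene-19,6β:15,16-diolide
Conditions: dimethyldioxirane (acetone solution), CH2Cl2, −20 → 0 °C
Reagents that add atoms: dimethyldioxirane, CC1(C)OO1
Why: Electrophilic epoxidation of the electron-rich tetrasubstituted alkene (the butenolide is inert) occurs on the α face because the axial C20 methyl and the 7β-acetate shield the β face, which sets the C9–O bond α and places the epoxide trans to the acetate.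

**Step 7**
Reactants: 9 7β-acetoxy-8α,9α-epoxylabd-13-ene-19,6β:15,16-diolide
Product: 11 8β-acetoxy-7β,9α-dihydroxylabd-13-ene-19,6β:15,16-diolide, via acetoxonium ion 10 (not isolated)
Conditions: TsOH·H2O (10 mol%), H2O (3 equiv), CH2Cl2, 0 °C
Reagents that add atoms: water, O
Why: Neighbouring-group participation: the 7β-acetate carbonyl opens the protonated epoxide at C8 from the β face (trans-diaxial opening with inversion, C9 keeps its α oxygen), and water hydrolyses the cis-fused 7β,8β-acetoxonium ion to the axial 8β-acetate and equatorial 7β-alcohol.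

**Step 8**
Reactants: 11 8β-acetoxy-7β,9α-dihydroxylabd-13-ene-19,6β:15,16-diolide
Product: 12 8β-acetoxy-9α-hydroxy-7-oxolabd-13-ene-19,6β:15,16-diolide
Conditions: Dess–Martin periodinane, CH2Cl2, 0 °C → rt
Reagents that add atoms: none
Why: Dess–Martin oxidation converts the only secondary alcohol into the C7 ketone under near-neutral conditions before the cis acetate can drift to O7; the tertiary 9α-OH and the tertiary acetate are untouched.

**Step 9**
Reactants: 12 8β-acetoxy-9α-hydroxy-7-oxolabd-13-ene-19,6β:15,16-diolide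
Product: 13 (13R)-8β-acetoxy-9α,13-epoxy-7-oxolabdane-19,6β:15,16-diolide
Conditions: DBU (0.3 equiv), CH2Cl2, rt
Reagents that add atoms: none
Why: Base-catalysed 5-exo intramolecular oxa-Michael addition of the 9α-alkoxide to C13 of the butenolide closes the spiro tetrahydrofuran; C13 is set under substrate control in a reversible step with little expected bias (about 1:1 to 2:1), so the 13R epimer is separated and the 13S epimer recycled under the same conditions.

**Compound list**
1 | (+)-marrubiin (15,16-epoxy-9α-hydroxylabda-13(16),14-dien-19,6β-olide) | C[C@@H]1C[C@H]2OC(=O)[C@@]3(C)CCC[C@@](C)([C@@H]23)[C@@]1(O)CCc1ccoc1 | starting material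
2 | furan endoperoxide (2,3,7-trioxabicyclo[2.2.1]hept-5-ene on the side chain, both facial isomers) | C[C@@H]1C[C@H]2OC(=O)[C@@]3(C)CCC[C@@](C)([C@@H]23)[C@@]1(O)CCC1=CC2OOC1O2 | intermediate (not isolated)
3 | 16-hydroxybutenolide (9α,16-dihydroxylabd-13-ene-19,6β:15,16-diolide, C16 epimers) | C[C@@H]1C[C@H]2OC(=O)[C@@]3(C)CCC[C@@](C)([C@@H]23)[C@@]1(O)CCC1=CC(=O)OC1O | intermediate (not isolated)
4 | 9α-hydroxylabd-13-ene-19,6β:15,16-diolide | C[C@@H]1C[C@H]2OC(=O)[C@@]3(C)CCC[C@@](C)([C@@H]23)[C@@]1(O)CCC1=CC(=O)OC1 | intermediate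
5 | labda-8,13-diene-19,6β:15,16-diolide | CC=1C[C@H]2OC(=O)[C@@]3(C)CCC[C@@](C)([C@@H]23)C=1CCC1=CC(=O)OC1 | intermediate
6 | 7-oxolabda-8,13-diene-19,6β:15,16-diolide | CC=1C(=O)[C@H]2OC(=O)[C@@]3(C)CCC[C@@](C)([C@@H]23)C=1CCC1=CC(=O)OC1 | intermediate
7 | 7β-hydroxylabda-8,13-diene-19,6β:15,16-diolide | CC=1[C@@H](O)[C@H]2OC(=O)[C@@]3(C)CCC[C@@](C)([C@@H]23)C=1CCC1=CC(=O)OC1 | intermediate
8 | 7β-acetoxylabda-8,13-diene-19,6β:15,16-diolide | CC=1[C@@H](OC(C)=O)[C@H]2OC(=O)[C@@]3(C)CCC[C@@](C)([C@@H]23)C=1CCC1=CC(=O)OC1 | intermediate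
9 | 7β-acetoxy-8α,9α-epoxylabd-13-ene-19,6β:15,16-diolide | C[C@@]12[C@@H](OC(C)=O)[C@H]3OC(=O)[C@@]4(C)CCC[C@@](C)([C@@H]34)[C@]1(CCC1=CC(=O)OC1)O2 | intermediate
10 | acetoxonium ion (7β,8β-fused 2-methyl-1,3-dioxolan-2-ylium, 9α-OH) | C[C@]12OC(C)=[O+][C@H]1[C@H]3OC(=O)[C@@]4(C)CCC[C@@](C)([C@@H]34)[C@@]2(O)CCC1=CC(=O)OC1 | intermediate (not isolated)
11 | 8β-acetoxy-7β,9α-dihydroxylabd-13-ene-19,6β:15,16-diolide | CC(=O)O[C@@]1(C)[C@@H](O)[C@H]2OC(=O)[C@@]3(C)CCC[C@@](C)([C@@H]23)[C@@]1(O)CCC1=CC(=O)OC1 | intermediate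
12 | 8β-acetoxy-9α-hydroxy-7-oxolabd-13-ene-19,6β:15,16-diolide | CC(=O)O[C@@]1(C)C(=O)[C@H]2OC(=O)[C@@]3(C)CCC[C@@](C)([C@@H]23)[C@@]1(O)CCC1=CC(=O)OC1 | intermediate
13 | (13R)-8β-acetoxy-9α,13-epoxy-7-oxolabdane-19,6β:15,16-diolide (CNP0259020.1) | CC(=O)O[C@@]1(C)C(=O)[C@H]2OC(=O)[C@@]3(C)CCC[C@@](C)([C@@H]23)[C@@]12CC[C@@]1(COC(=O)C1)O2 | target

**Totals**
Total step count: 9. Longest linear sequence: 9 (fully linear from 1).

**Three steps most likely to fail**

Step 3. C7 is inductively deactivated by the lactone oxygen on C6, so oxidation at C11 may compete or the reaction may stall. Fallback, from 5 back to 6: SeO2 (cat.) with t-BuOOH in CH2Cl2 hydroxylates by an ene reaction followed by a [2,3]-sigmatropic shift, which prefers the ring methylene and returns the double bond to C8–C9. This gives the 7α-allylic alcohol F1, and MnO2 in CH2Cl2 oxidises it to 6.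

Step 7. The kinetic axial 8β-acetate must form and survive; direct hydrolysis or acyl drift to O7 gives the wrong monoacetate. Fallback, from 9 to 13: open the epoxide with catalytic HClO4 in aqueous THF without regard to the ester position, which gives 11 mixed with its acyl-shifted isomer, the 7β-acetoxy-8β,9α-diol F2. K2CO3 in MeOH then removes the acetate and closes the spiro ether in the same pot, giving the spiro 7β,8β-diol F3 (13R epimer separated). Dess–Martin oxidation gives the tertiary ketol F4, and Ac2O with catalytic Sc(OTf)3 in MeCN at −20 °C acetylates its only hydroxyl to give 13.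

Step 9. The β-hydroxy ketone 12 may undergo retro-aldol opening of ring B under base, and C13 may form unselectively. Fallback, from 11 to 13: close the ether before the ketone exists. TESCl and imidazole in DMF protect the 7β-OH as the silyl ether F5. DBU then closes the spiro ring to the spiro silyl ether F6, where neither retro-aldol nor acyl shift is possible. HF·pyridine in THF frees the spiro 7β-alcohol F7, and Dess–Martin oxidation gives 13.

**Further compounds**
F1 | step 3 | 7α-hydroxylabda-8,13-diene-19,6β:15,16-diolide | CC=1[C@H](O)[C@H]2OC(=O)[C@@]3(C)CCC[C@@](C)([C@@H]23)C=1CCC1=CC(=O)OC1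
F2 | step 7 | 7β-acetoxy-8β,9α-dihydroxylabd-13-ene-19,6β:15,16-diolide | O[C@@]1(C)[C@@H](OC(C)=O)[C@H]2OC(=O)[C@@]3(C)CCC[C@@](C)([C@@H]23)[C@@]1(O)CCC1=CC(=O)OC1
F3 | step 7 | (13R)-9α,13-epoxy-7β,8β-dihydroxylabdane-19,6β:15,16-diolide | O[C@@]1(C)[C@@H](O)[C@H]2OC(=O)[C@@]3(C)CCC[C@@](C)([C@@H]23)[C@@]12CC[C@@]1(COC(=O)C1)O2
F4 | step 7 | (13R)-9α,13-epoxy-8β-hydroxy-7-oxolabdane-19,6β:15,16-diolide | O[C@@]1(C)C(=O)[C@H]2OC(=O)[C@@]3(C)CCC[C@@](C)([C@@H]23)[C@@]12CC[C@@]1(COC(=O)C1)O2
F5 | step 9 | 8β-acetoxy-9α-hydroxy-7β-(triethylsilyloxy)labd-13-ene-19,6β:15,16-diolide | CC(=O)O[C@@]1(C)[C@@H](O[Si](CC)(CC)CC)[C@H]2OC(=O)[C@@]3(C)CCC[C@@](C)([C@@H]23)[C@@]1(O)CCC1=CC(=O)OC1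
F6 | step 9 | (13R)-8β-acetoxy-9α,13-epoxy-7β-(triethylsilyloxy)labdane-19,6β:15,16-diolide | CC(=O)O[C@@]1(C)[C@@H](O[Si](CC)(CC)CC)[C@H]2OC(=O)[C@@]3(C)CCC[C@@](C)([C@@H]23)[C@@]12CC[C@@]1(COC(=O)C1)O2
F7 | step 9 | (13R)-8β-acetoxy-9α,13-epoxy-7β-hydroxylabdane-19,6β:15,16-diolide | CC(=O)O[C@@]1(C)[C@@H](O)[C@H]2OC(=O)[C@@]3(C)CCC[C@@](C)([C@@H]23)[C@@]12CC[C@@]1(COC(=O)C1)O2
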